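**Assumption:** the target SMILES has no stereocentre and the molecule is achiral, so "single enantiomer" calls for no stereocontrol; 2,4-dimethoxy-6-methylbenzaldehyde and 3-fluoro-5-methylanisole are taken as commercial. The route is a paper design and has not been run.

## Retrosynthetic overview

1. Last step: global O-demethylation of the octamethyl ether (eight ArOMe to ArOH, both methyl esters kept).
2. Two diaryl ether C–O bonds: double SNAr of a central bis-phenol (rings B–C–B) with two copies of a ring A fluoride activated by ortho-CHO and ortho-CO2Me.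
3. Two diarylmethane C–C bonds: a ring B aryllithium (lithiated between its two OMe groups) adds twice to a ring C dialdehyde, then ionic deoxygenation; this fixes the 4,6-pattern on the orcinol core with no regiochemical question.
4. Ring B phenol by Dakin oxidation of the commercial aldehyde; ring A fluoride from 3-fluoro-5-methylanisole by ortho-lithiation/formylation, para-bromination and Pd-carbonylation.
5. No ring is formed: all five benzene rings come from commercial arenes, assembled in the order B, then B–C–B, then A–B–C–B–A.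

## Route

Step 1
Reactants: 1 2,4-dimethoxy-6-methylbenzaldehyde
Product: 3 2,4-dimethoxy-6-methylphenol, via aryl formate 2 (not isolated)
Conditions: mCPBA, CH2Cl2, 0 °C to rt; then K2CO3 (cat.), MeOH, rt
Reagents that add atoms: mCPBA OOC(=O)c1cccc(Cl)c1
Why: Dakin-type Baeyer–Villiger oxidation; the electron-rich aryl group migrates to oxygen and the formate is methanolysed.

Step 2
Reactants: 3 2,4-dimethoxy-6-methylphenol
Product: 4 1,5-dimethoxy-2-(methoxymethoxy)-3-methylbenzene
Conditions: NaH, MOMCl, DMF, 0 °C to rt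
Reagents that add atoms: chloromethyl methyl ether COCCl
Why: Williamson-type O-alkylation; the MOM ether tolerates n-BuLi and falls off in the acidic step 5.

Step 3
Reactants: 1 2,4-dimethoxy-6-methylbenzaldehyde
Product: 5 4,6-dimethoxy-2-methylbenzene-1,3-dicarbaldehyde
Conditions: Cl2CHOMe, TiCl4, CH2Cl2, 0 °C to rt; then ice/H2O
Reagents that add atoms: dichloromethyl methyl ether COC(Cl)Cl; water O
Why: Rieche formylation (electrophilic aromatic substitution) at the position para to one OMe and ortho to the other; the site between the two OMe groups is more hindered and not attacked.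

Step 4
Reactants: 4 1,5-dimethoxy-2-(methoxymethoxy)-3-methylbenzene (2.3 equiv); 5 4,6-dimethoxy-2-methylbenzene-1,3-dicarbaldehyde
Product: 7 (4,6-dimethoxy-2-methyl-1,3-phenylene)bis{[2,6-dimethoxy-3-(methoxymethoxy)-4-methylphenyl]methanol} (meso/racemic mixture), via aryllithium 6 (not isolated)
Conditions: n-BuLi, THF, 0 °C to rt; then 5, −78 °C to 0 °C; H2O
Reagents that add atoms: none
Why: Directed ortho-metalation at the C–H flanked by two OMe groups, then twofold 1,2-addition to the non-enolisable dialdehyde; the two carbinol centres form without control and are erased in step 5.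

Step 5
Reactants: 7 bis-carbinol
Product: 9 3,3'-[(4,6-dimethoxy-2-methyl-1,3-phenylene)bis(methylene)]bis(2,4-dimethoxy-6-methylphenol), via bis-MOM diarylmethane 8 (not isolated)
Conditions: Et3SiH, TFA, CH2Cl2, 0 °C to rt
Reagents that add atoms: none
Why: Ionic hydrogenation of the doubly benzylic, electron-rich carbinols; TFA also cleaves both MOM ethers, and the silane traps the methoxymethyl cation.

Step 6
Reactants: 10 1-fluoro-3-methoxy-5-methylbenzene (3-fluoro-5-methylanisole)
Product: 12 2-fluoro-6-methoxy-4-methylbenzaldehyde, via aryllithium 11 (not isolated)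
Conditions: n-BuLi, THF, −78 °C; then DMF, −78 °C to 0 °C; H2O
Reagents that add atoms: N,N-dimethylformamide CN(C)C=O
Why: Directed ortho-metalation at the C–H between F and OMe (both direct there), then formylation; −78 °C prevents aryne formation from the ortho-fluoro aryllithium.

Step 7
Reactants: 12 2-fluoro-6-methoxy-4-methylbenzaldehyde
Product: 13 3-bromo-2-fluoro-6-methoxy-4-methylbenzaldehyde
Conditions: NBS, DMF, rt, dark
Reagents that add atoms: N-bromosuccinimide O=C1CCC(=O)N1Br
Why: Electrophilic aromatic bromination para to OMe (also ortho to F, meta to CHO); this is the less hindered of the two free positions.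

Step 8
Reactants: 13 3-bromo-2-fluoro-6-methoxy-4-methylbenzaldehyde
Product: 14 methyl 2-fluoro-3-formyl-4-methoxy-6-methylbenzoate
Conditions: PdCl2(dppf) (5 mol %), CO (3 bar), NaOAc, MeOH, 70 °C
Reagents that add atoms: carbon monoxide [C-]#[O+]; methanol CO
Why: Pd-catalysed methoxycarbonylation (Heck carbonylation) of the aryl bromide; the weak acetate base and moderate temperature spare the activated C–F bond.

Step 9
Reactants: 9 bis-phenol; 14 methyl 2-fluoro-3-formyl-4-methoxy-6-methylbenzoate (2.5 equiv)
Product: 15 dimethyl 2,2'-{(4,6-dimethoxy-2-methyl-1,3-phenylene)bis[methylene(2,4-dimethoxy-6-methyl-3,1-phenylene)oxy]}bis(3-formyl-4-methoxy-6-methylbenzoate) (octa-O-methyl praesorether G)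
Conditions: Cs2CO3, DMSO, 80 °C, N2
Reagents that add atoms: none
Why: Twofold SNAr; the caesium phenoxide displaces fluoride from a carbon flanked by ortho-CHO and ortho-CO2Me, and the only free OH groups in 9 are the two to be arylated.

Step 10
Reactants: 15 octa-O-methyl praesorether G
Product: 16 praesorether G
Conditions: BBr3 (about 20 equiv), CH2Cl2, −78 °C to 0 °C; ice/H2O
Reagents that add atoms: none
Why: Lewis-acid ether cleavage of all eight aryl methyl ethers; diaryl ethers, diarylmethanes and the hindered methyl esters persist at or below 0 °C, and the aldehydes are restored on aqueous work-up.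

## Compound list

1 | 2,4-dimethoxy-6-methylbenzaldehyde | COc1cc(C)c(C=O)c(OC)c1 | starting material
2 | 2,4-dimethoxy-6-methylphenyl formate | COc1cc(C)c(OC=O)c(OC)c1 | intermediate (not isolated)
3 | 2,4-dimethoxy-6-methylphenol | COc1cc(C)c(O)c(OC)c1 | intermediate
4 | 1,5-dimethoxy-2-(methoxymethoxy)-3-methylbenzene | COCOc1c(C)cc(OC)cc1OC | intermediate
5 | 4,6-dimethoxy-2-methylbenzene-1,3-dicarbaldehyde | COc1cc(OC)c(C=O)c(C)c1C=O | intermediate
6 | [2,6-dimethoxy-3-(methoxymethoxy)-4-methylphenyl]lithium | COCOc1c(C)cc(OC)c([Li])c1OC | intermediate (not isolated)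
7 | (4,6-dimethoxy-2-methyl-1,3-phenylene)bis{[2,6-dimethoxy-3-(methoxymethoxy)-4-methylphenyl]methanol}, two carbinol centres as an unassigned meso/racemic mixture | COc1cc(OC)c(C(O)c2c(OC)c(OCOC)c(C)cc2OC)c(C)c1C(O)c1c(OC)c(OCOC)c(C)cc1OC | intermediate
8 | 1,1'-[(4,6-dimethoxy-2-methyl-1,3-phenylene)bis(methylene)]bis[2,6-dimethoxy-3-(methoxymethoxy)-4-methylbenzene] | COc1cc(OC)c(Cc2c(OC)c(OCOC)c(C)cc2OC)c(C)c1Cc1c(OC)c(OCOC)c(C)cc1OC | intermediate (not isolated)
9 | 3,3'-[(4,6-dimethoxy-2-methyl-1,3-phenylene)bis(methylene)]bis(2,4-dimethoxy-6-methylphenol) | COc1cc(OC)c(Cc2c(OC)c(O)c(C)cc2OC)c(C)c1Cc1c(OC)c(O)c(C)cc1OC | intermediate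
10 | 1-fluoro-3-methoxy-5-methylbenzene (3-fluoro-5-methylanisole) | COc1cc(C)cc(F)c1 | starting material
11 | (2-fluoro-6-methoxy-4-methylphenyl)lithium | COc1cc(C)cc(F)c1[Li] | intermediate (not isolated)
12 | 2-fluoro-6-methoxy-4-methylbenzaldehyde | COc1cc(C)cc(F)c1C=O | intermediate
13 | 3-bromo-2-fluoro-6-methoxy-4-methylbenzaldehyde | COc1cc(C)c(Br)c(F)c1C=O | intermediate
14 | methyl 2-fluoro-3-formyl-4-methoxy-6-methylbenzoate | COC(=O)c1c(C)cc(OC)c(C=O)c1F | intermediate
15 | dimethyl 2,2'-{(4,6-dimethoxy-2-methyl-1,3-phenylene)bis[methylene(2,4-dimethoxy-6-methyl-3,1-phenylene)oxy]}bis(3-formyl-4-methoxy-6-methylbenzoate) | COC(=O)c1c(C)cc(OC)c(C=O)c1Oc1c(C)cc(OC)c(Cc2c(OC)cc(OC)c(Cc3c(OC)cc(C)c(Oc4c(C=O)c(OC)cc(C)c4C(=O)OC)c3OC)c2C)c1OC | intermediate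
16 | praesorether G, dimethyl 2,2'-{(4,6-dihydroxy-2-methyl-1,3-phenylene)bis[methylene(2,4-dihydroxy-6-methyl-3,1-phenylene)oxy]}bis(3-formyl-4-hydroxy-6-methylbenzoate) | COC(=O)c1c(C)cc(O)c(C=O)c1Oc1c(C)cc(O)c(Cc2c(O)cc(O)c(Cc3c(O)cc(C)c(Oc4c(C=O)c(O)cc(C)c4C(=O)OC)c3O)c2C)c1O | target

## Step count and risks

Total step count: 10.
Longest linear sequence: 6 steps (steps 1, 2, 4, 5, 9, 10, from compound 1 to compound 16).

The three steps most likely to fail:

**Step 9 (double SNAr to two tetra-ortho-substituted diaryl ethers).** The hindered phenoxide may react slowly or attack the ester of 14. The fallback sets out from 9 and 13 and comes back at 15; it makes the ether before the ester. Bis-phenol 9 is heated with bromo-fluoro aldehyde 13 (Cs2CO3, DMSO, 90 °C). The fluoride of 13 is activated by the ortho-CHO and ortho-Br, is less hindered than in 14 and carries no ester, so this gives 2,2'-{(4,6-dimethoxy-2-methyl-1,3-phenylene)bis[methylene(2,4-dimethoxy-6-methyl-3,1-phenylene)oxy]}bis(3-bromo-6-methoxy-4-methylbenzaldehyde) F3. With no labile C–F left, F3 is then carbonylated twice under forcing conditions (Pd(OAc)2, Xantphos, CO 5 bar, NaOAc, MeOH/toluene, 100 °C) to give 15.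

**Step 10 (eightfold demethylation with both methyl esters intact).** Partial ester cleavage would give mixtures. The fallback sets out from 15 and comes back at 16; it accepts ester loss and restores the esters. Compound 15 is treated with excess BBr3 in CH2Cl2 at rt to 40 °C until all ethers and both esters are cleaved, giving 2,2'-{(4,6-dihydroxy-2-methyl-1,3-phenylene)bis[methylene(2,4-dihydroxy-6-methyl-3,1-phenylene)oxy]}bis(3-formyl-4-hydroxy-6-methylbenzoic acid) F4. F4 is then titrated with TMSCHN2 (2.1 equiv, toluene/MeOH, 0 °C), which methylates the two carboxylic acids much faster than the phenols, to give 16.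

**Step 8 (carbonylation next to an activated C–F bond).** Methanol and base could displace the fluoride, or the hindered bromide could react sluggishly. The fallback sets out from 13 and comes back at 14; it replaces Pd catalysis by organomagnesium carboxylation. Aldehyde 13 is protected with HC(OMe)3 and TsOH (cat.) in MeOH as 2-bromo-4-(dimethoxymethyl)-3-fluoro-5-methoxy-1-methylbenzene F1. Bromine–magnesium exchange with i-PrMgCl·LiCl (THF, −20 °C) and quenching with methyl chloroformate gives methyl 3-(dimethoxymethyl)-2-fluoro-4-methoxy-6-methylbenzoate F2. Hydrolysis of the acetal (1 M HCl, THF, rt) gives 14.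

## Further compounds

F1 | step 8 | 2-bromo-4-(dimethoxymethyl)-3-fluoro-5-methoxy-1-methylbenzene | COc1cc(C)c(Br)c(F)c1C(OC)OC
F2 | step 8 | methyl 3-(dimethoxymethyl)-2-fluoro-4-methoxy-6-methylbenzoate | COC(=O)c1c(C)cc(OC)c(C(OC)OC)c1F
F3 | step 9 | 2,2'-{(4,6-dimethoxy-2-methyl-1,3-phenylene)bis[methylene(2,4-dimethoxy-6-methyl-3,1-phenylene)oxy]}bis(3-bromo-6-methoxy-4-methylbenzaldehyde) | O=Cc1c(OC)cc(C)c(Br)c1Oc1c(C)cc(OC)c(Cc2c(OC)cc(OC)c(Cc3c(OC)cc(C)c(Oc4c(C=O)c(OC)cc(C)c4Br)c3OC)c2C)c1OC
F4 | step 10 | 2,2'-{(4,6-dihydroxy-2-methyl-1,3-phenylene)bis[methylene(2,4-dihydroxy-6-methyl-3,1-phenylene)oxy]}bis(3-formyl-4-hydroxy-6-methylbenzoic acid) | O=C(O)c1c(C)cc(O)c(C=O)c1Oc1c(C)cc(O)c(Cc2c(O)cc(O)c(Cc3c(O)cc(C)c(Oc4c(C=O)c(O)cc(C)c4C(=O)O)c3O)c2C)c1O
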